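Ochre lost substrate.

all flasks: free enzyme 0.05 mol%
- red: substrate 0.034 M; temperature −15 °C; run made earlier
- ochre: substrate 0.075 M; temperature 18 °C; run made earlier
- birch: substrate 0.050 M; temperature 30 °C; time 25 min
- maple: substrate 0.050 M; at 30 °C until 8.0 min, from then on at −30 °C; time 25 min
- elm: substrate 0.050 M; temperature −30 °C; time 25 min
- larch: substrate 0.050 M; temperature 0 °C; time 25 min

| run | time / min | target / % | substrate / % |
|---|---|---|---|
| red | 25.0 | 59.3 | 38.6 |
| red | 60.0 | 74.9 | 23.9 |
| red | 120 | 83.2 | 13.5 |
| red | 300 | 91.9 | 7.5 |
| ochre | 15.0 | 86.2 | 1.9 |
| ochre | 25.0 | 87.5 | 2.5 |
| ochre | 50.0 | 87.7 | 0.2 |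

(scatter of a reading: 1 percentage point)

1. the flask with the highest amount of target, in percent of the substrate charged ("all alike" if they lie within 1.5 percentage points) (birch / maple / elm / larch / all alike)
2. final target, as a percentage of the substrate charged, in birch
3. final target, as a percentage of the substrate charged, in maple
4. final target, as a percentage of the substrate charged, in elm
5. final target, as a percentage of the substrate charged, in larch

- the analysis behind the earlier runs scatters by 1 percentage point, standard deviation

1. In ochre's last reading, 12.1% of the charge is neither target nor substrate. This missing substrate stands to target as 0.138.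

2. Red's missing share averages 1.80%, comparable to a scatter of 1 percentage point and so not to be read from a single reading; its 4 readings are therefore pooled, and the same ratio reads 0.0233. Red and ochre differ in both temperature and charge, so two extreme readings are possible. In each, the logarithm is carried on in a straight line with temperature.

3. First extreme: the loss route and the target route have the same order in substrate, so the charge does not count. This ratio, the inverse of a selectivity factor, then reaches 0.264 at birch's temperature, and birch ends near 79.1%.

4. Second extreme: the target route runs one order higher, so the ratio grows as [substrate] falls and a run's ratio goes inversely with its charge. Red points this way: first-order decay from its first two readings gives 0.893% of substrate at 300 min, but the reading is 7.5%. Ochre then gives 0.0103 M for the loss concentration, the charge times the ratio of missing substrate to target. Red gives 7.91 × 10⁻⁴ M. Carried to birch this is 0.0264 M, so birch ends near 65.5%.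

5. Birch should lie between these, nearer the second, and maple close to birch. Larch, at 0.00255 M, has a ceiling of 95.2%. It is warmer and more concentrated than red, whose target reads 59.3% at 25.0 min, so larch should come highest. Elm, colder than red, should stay near or below that reading.

The forecast calls birch “complete within minutes” and gives 82% there, above both extremes, then 81% for maple, 24% for elm, 87% for larch, and larch as highest.

The flasks give 69.4% in birch, 69.2% in maple, 49.3% in elm and 84.7% in larch, so larch stands highest.

    substrate + free enzyme → target + free enzyme, rate k1*[substrate]^2.5*[free enzyme]/(1 + ([substrate]/Kh1)^2.5) (0.0523 M, k = 2.73 × 10⁵ /M².5/s, Ea = 18.0 kJ/mol)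
    substrate → uncatalysed product (k = 0.00315 /s, Ea = 92.0 kJ/mol)
    free enzyme → unfolded enzyme (k = 1.30 × 10⁻⁵ /s, Ea = 183 kJ/mol)
    2 free enzyme ⇌ resting dimer, settled at all times (K = 29700 /M, ΔH = −46.0 kJ/mol)
    (constants at 30 °C)

At larch's end, uncatalysed product stands to target as 0.0285, so its loss concentration reads 0.00143 M, less than the 0.00255 M carried down from ochre's 0.0103 M. A neighbour flask repeats larch with 0.085 M of substrate, at the same temperature and time. Larch's value divided by that charge gives a ratio of 0.0168. That neighbour flask ends with 1.54% uncatalysed product against 92.0% target, a ratio of 0.0167.

All runs are calculated for an exercise, and the scatter is random.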